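**Retrosynthetic overview**

- Feature: on ring A, O1 (on C8a) and the acyl carbon C4 (on C4a) are ortho neighbours, and O1 must flank the geranyl-bearing C8, not C6.
- Target ⇐ (2S)-8-geranyl-5,7-dimethoxyflavanone (chelation-controlled cleavage of the C5 methyl ether) ⇐ 8-geranyl-5,7-dimethoxyflavone (enantioselective CuH 1,4-reduction sets C2).
- Flavone ⇐ C4a≡C8a aryne + 3-phenylpropiolic acid: C8a–O1 and C4a–C4 by aryne insertion into the acid C–O bond, then O1–C2 by 6-endo-dig closure of ring C.
- Aryne precursor ⇐ 3,5-dimethoxyphenol via its O-diethylcarbamate: two successive directed ortho-metalations (SiMe3, then geranyl through the arylcopper), then carbamate → triflate.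
- Ring order: ring A is bought, ring B comes with the acid, ring C is the only ring formed (step 6).

Key step: step 6

Remark on the design: both ortho substituents of the aryne precursor are introduced through one carbamate directing group. This avoids electrophilic bromination of the phenol (C2/C4 mixtures) and phenoxide C-allylation (O/C and ortho/para mixtures, acid-labile aryl–silicon bond).

Assumption: (S)-DTBM-SEGPHOS is taken to deliver hydride to the face of C2 that gives the (2S)-flavanone; the sense is to be checked on the first run and the (R)-ligand used if it is the reverse.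

Geranyl = (2E)-3,7-dimethylocta-2,6-dien-1-yl throughout.

**Route**

Step 1
Reactants: 1 3,5-dimethoxyphenol
Product: 2 3,5-dimethoxyphenyl N,N-diethylcarbamate
Conditions: ClCONEt2 (1.2 equiv), K2CO3, MeCN, reflux
Reagents that add atoms: N,N-diethylcarbamoyl chloride, CCN(CC)C(Cl)=O
Why: The phenoxide formed with K2CO3 is O-acylated by the carbamoyl chloride (carbamoylation), which installs the directing group used for both later metalations.

Step 2
Reactants: 2 3,5-dimethoxyphenyl N,N-diethylcarbamate
Product: 4 3,5-dimethoxy-2-(trimethylsilyl)phenyl N,N-diethylcarbamate, via 2-lithio carbamate 3 (not isolated)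
Conditions: s-BuLi (1.1 equiv), TMEDA, THF, −78 °C; then TMSCl, −78 °C → rt
Reagents that add atoms: chlorotrimethylsilane, C[Si](C)(C)Cl
Why: Directed ortho-metalation, in which carbamate and the neighbouring methoxy group jointly direct s-BuLi to C2 (the two ortho carbons are equivalent by symmetry), and the aryllithium is silylated at −78 °C before an anionic ortho-Fries shift can set in.

Step 3
Reactants: 4 3,5-dimethoxy-2-(trimethylsilyl)phenyl N,N-diethylcarbamate; 5 geranyl bromide
Product: 8 2-geranyl-3,5-dimethoxy-6-(trimethylsilyl)phenyl N,N-diethylcarbamate, via 6-lithio carbamate 6 (not isolated), via arylcopper 7 (not isolated)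
Conditions: s-BuLi (1.2 equiv), TMEDA, THF, −78 °C; CuBr·SMe2 (1.2 equiv), −78 → −40 °C; then 5 (1.3 equiv), −78 → 0 °C
Reagents that add atoms: none
Why: A second directed ortho-metalation is steered to the remaining ortho carbon C6 (flanked by carbamate and methoxy, favoured over C4 between the two methoxy groups), and the derived arylcopper substitutes the primary allylic bromide at its α-carbon (copper-mediated SN2 allylation) with the E double bond retained.

Step 4
Reactants: 8 2-geranyl-3,5-dimethoxy-6-(trimethylsilyl)phenyl N,N-diethylcarbamate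
Product: 9 2-geranyl-3,5-dimethoxy-6-(trimethylsilyl)phenol
Conditions: LiAlH4, THF, 0 °C → reflux; then H2O, 15 % aq. NaOH, H2O
Reagents that add atoms: none
Why: Hydride reduces the carbamate carbonyl and expels the phenoxide (reductive carbamate cleavage), the aryl–silicon bond, methyl ethers and isolated alkenes being inert to LiAlH4, and the basic work-up avoids protodesilylation of the electron-rich arylsilane.

Step 5
Reactants: 9 2-geranyl-3,5-dimethoxy-6-(trimethylsilyl)phenol
Product: 11 6-geranyl-3,5-dimethoxy-2-(trimethylsilyl)phenyl trifluoromethanesulfonate, via lithium phenoxide 10 (not isolated)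
Conditions: n-BuLi (1.05 equiv), Et2O, −78 °C; then Tf2O, −78 → 0 °C
Reagents that add atoms: trifluoromethanesulfonic anhydride, O=S(=O)(OS(=O)(=O)C(F)(F)F)C(F)(F)F
Why: The lithium phenoxide is O-sulfonylated by Tf2O at low temperature (aryl triflate formation, the usual last step of ortho-silylaryl triflate syntheses), faster than any reaction of the anhydride with the alkenes or the arene.

Step 6
Reactants: 11 6-geranyl-3,5-dimethoxy-2-(trimethylsilyl)phenyl trifluoromethanesulfonate; 12 3-phenylpropiolic acid
Product: 16 8-geranyl-5,7-dimethoxyflavone, via aryne 13 (not isolated), via ortho-caesiated aryl phenylpropiolate 14 (not isolated), via caesium 2-(phenylpropioloyl)phenoxide 15 (not isolated)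
Conditions: 12 (1.2 equiv), CsF (4 equiv), THF, 125 °C, sealed tube
Reagents that add atoms: none
Why: Fluoride removes SiMe3 from C4a and triflate leaves C8a to give aryne 13; the carboxylate of 12 adds through oxygen to C8a, the aryl anion at C4a attacks the adjacent ester carbonyl through a four-membered transition state, and collapse of that adduct leaves the acyl group on C4a and a phenoxide on C8a (net insertion of the aryne into the acid C–O bond). The closest known reaction type is the fluoride-induced aryne/carboxylic acid C–O insertion run at about 125 °C, which with arylpropiolic acids leads on to flavones. Ring C then closes by 6-endo-dig oxa-Michael addition of the C8a phenoxide (O1) to the ynone β-carbon (C2), and the vinyl anion takes up the proton brought in by the acid at C3; no stereocentre is formed. The selectivity needed is oxygen attack at C8a and not C4a: the C5 methoxy group inductively stabilises the developing carbanion at C4a and distorts the aryne so that C8a is the more electrophilic carbon, which should outweigh the steric effect of the C8 methylene and the weak opposing effect of the C7 methoxy group. Because O1 is the only phenolic oxygen ever generated, a 6-geranyl isomer cannot arise, and the 6-endo mode is favoured over 5-exo (aurone) closure by the conjugate polarisation of the aryl ynone at this temperature.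

Step 7
Reactants: 16 8-geranyl-5,7-dimethoxyflavone
Product: 18 (2S)-8-geranyl-5,7-dimethoxyflavanone, via silyl enol ether 17 (not isolated)
Conditions: Cu(OAc)2 (5 mol %), (S)-DTBM-SEGPHOS (5.5 mol %), (EtO)2MeSiH (1.5 equiv), toluene, 0 °C → rt; then 10 % aq. citric acid, THF, rt
Reagents that add atoms: none
Why: Ligated copper hydride delivers hydride to C2 of the vinylogous ester in 1,4-fashion (asymmetric CuH conjugate reduction, known for 2-substituted chromones), the chiral bisphosphine differentiating the two faces of the planar pyranone so that C2 is set as S under catalyst control, while trapping of the enolate as silyl enol ether 17 shields C4 from over-reduction and the unactivated trisubstituted alkenes are not hydrocuprated.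

Step 8
Reactants: 18 (2S)-8-geranyl-5,7-dimethoxyflavanone
Product: 19 (2S)-8-geranyl-5-hydroxy-7-methoxyflavanone (target)
Conditions: MgI2·OEt2 (3 equiv), THF, 50 °C; then cold 0.5 M aq. HCl
Reagents that add atoms: none
Why: Mg2+ chelates the C4 carbonyl and the peri C5 methoxy oxygen and iodide cleaves that activated O–CH3 bond by SN2 (chelation-controlled demethylation, a reagent known to spare prenyl-type side chains on 5-methoxyflavanones), whereas the unchelated C7 methyl ether stays, and without base C3 is not enolised so the C2 configuration should be retained.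

**Compound list**

1 | 3,5-dimethoxyphenol | COc1cc(O)cc(OC)c1 | starting material
2 | 3,5-dimethoxyphenyl N,N-diethylcarbamate | CCN(CC)C(=O)Oc1cc(OC)cc(OC)c1 | intermediate
3 | 2-lithio-3,5-dimethoxyphenyl N,N-diethylcarbamate | CCN(CC)C(=O)Oc1cc(OC)cc(OC)c1[Li] | intermediate (not isolated)
4 | 3,5-dimethoxy-2-(trimethylsilyl)phenyl N,N-diethylcarbamate | CCN(CC)C(=O)Oc1cc(OC)cc(OC)c1[Si](C)(C)C | intermediate
5 | geranyl bromide, (2E)-1-bromo-3,7-dimethylocta-2,6-diene | CC(C)=CCC/C(C)=C/CBr | starting material
6 | 2-lithio-3,5-dimethoxy-6-(trimethylsilyl)phenyl N,N-diethylcarbamate | CCN(CC)C(=O)Oc1c([Li])c(OC)cc(OC)c1[Si](C)(C)C | intermediate (not isolated)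
7 | [2-(diethylcarbamoyloxy)-4,6-dimethoxy-3-(trimethylsilyl)phenyl]copper | CCN(CC)C(=O)Oc1c([Cu])c(OC)cc(OC)c1[Si](C)(C)C | intermediate (not isolated)
8 | 2-geranyl-3,5-dimethoxy-6-(trimethylsilyl)phenyl N,N-diethylcarbamate | CCN(CC)C(=O)Oc1c(C/C=C(\C)CCC=C(C)C)c(OC)cc(OC)c1[Si](C)(C)C | intermediate
9 | 2-geranyl-3,5-dimethoxy-6-(trimethylsilyl)phenol | Oc1c(C/C=C(\C)CCC=C(C)C)c(OC)cc(OC)c1[Si](C)(C)C | intermediate
10 | lithium 2-geranyl-3,5-dimethoxy-6-(trimethylsilyl)phenoxide | [Li+].[O-]c1c(C/C=C(\C)CCC=C(C)C)c(OC)cc(OC)c1[Si](C)(C)C | intermediate (not isolated)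
11 | 6-geranyl-3,5-dimethoxy-2-(trimethylsilyl)phenyl trifluoromethanesulfonate | COc1cc(OC)c([Si](C)(C)C)c(OS(=O)(=O)C(F)(F)F)c1C/C=C(\C)CCC=C(C)C | intermediate
12 | 3-phenylpropiolic acid | OC(=O)C#Cc1ccccc1 | starting material
13 | 3-geranyl-4,6-dimethoxybenzyne (triple bond between the former C–Si and C–OTf carbons) | COC1=C(C/C=C(\C)CCC=C(C)C)C#CC(OC)=C1 | intermediate (not isolated)
14 | caesium salt of 2-geranyl-3,5-dimethoxyphenyl 3-phenylpropiolate carrying the carbanion at C6 | COc1cc(OC)c(C/C=C(\C)CCC=C(C)C)c(OC(=O)C#Cc2ccccc2)[c-]1.[Cs+] | intermediate (not isolated)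
15 | caesium 2-geranyl-3,5-dimethoxy-6-(3-phenylpropioloyl)phenoxide | COc1cc(OC)c(C(=O)C#Cc2ccccc2)c([O-])c1C/C=C(\C)CCC=C(C)C.[Cs+] | intermediate (not isolated)
16 | 8-geranyl-5,7-dimethoxyflavone | COc1cc(OC)c2c(c1C/C=C(\C)CCC=C(C)C)oc(-c1ccccc1)cc2=O | intermediate
17 | (2S)-4-[diethoxy(methyl)silyloxy]-8-geranyl-5,7-dimethoxy-2-phenyl-2H-chromene | COc1cc(OC)c2c(c1C/C=C(\C)CCC=C(C)C)O[C@H](c1ccccc1)C=C2O[Si](C)(OCC)OCC | intermediate (not isolated)
18 | (2S)-8-geranyl-5,7-dimethoxyflavanone | COc1cc(OC)c2c(c1C/C=C(\C)CCC=C(C)C)O[C@H](c1ccccc1)CC2=O | intermediate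
19 | (2S)-8-geranyl-5-hydroxy-7-methoxyflavanone | COc1cc(O)c2c(c1C/C=C(\C)CCC=C(C)C)O[C@H](c1ccccc1)CC2=O | target

**Step count**

Total steps: 8. Longest linear sequence: 8 steps (from 1 to 19).

**Steps most likely to fail**

Step 6. The aryl anion at C4a may be protonated before it reaches the ester carbonyl, so the sequence stops at the simple aryl ester. The carboxylate may add at C4a under the steric pressure of the C8 side chain, or the propiolate may decarboxylate at 125 °C. The fallback sets out from 2 and returns at 16, and builds the same ortho O1/C4 pattern by ortho-specific formylation: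
- Directed ortho-metalation of 2 (s-BuLi, TMEDA, −78 °C), transmetalation with CuBr·SMe2 and alkylation with 5 should give 2-geranyl-3,5-dimethoxyphenyl N,N-diethylcarbamate F1.
- LiAlH4 in THF frees 2-geranyl-3,5-dimethoxyphenol F2.
- MgCl2, Et3N and paraformaldehyde in MeCN at reflux place the formyl group on the only free ortho carbon to give 3-geranyl-2-hydroxy-4,6-dimethoxybenzaldehyde F3.
- PhC≡CLi (2.5 equiv, THF, −78 → 0 °C) adds to the aldehyde to give racemic 2-geranyl-6-(1-hydroxy-3-phenylprop-2-yn-1-yl)-3,5-dimethoxyphenol F4.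
- MnO2 in CH2Cl2 oxidises the propargylic alcohol to 1-(3-geranyl-2-hydroxy-4,6-dimethoxyphenyl)-3-phenylprop-2-yn-1-one F5, the free phenol of 15.
- Et2NH in EtOH closes ring C by way of the enaminone to flavone 16.

Step 7. Hydride transfer to the electron-rich vinylogous ester may be slow, facial discrimination may be insufficient, or the copper enolate may lose the phenoxide by β-elimination and open ring C. The fallback sets out from 16 and returns at 18, and sets C2 by kinetic resolution instead of face-selective hydride delivery:
- Non-selective 1,4-reduction with LiBH(s-Bu)3 in THF at −78 °C should give racemic 8-geranyl-5,7-dimethoxyflavanone F6.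
- Asymmetric transfer hydrogenation with Cp*RhCl(TsDPEN) in HCO2H/Et3N, using the catalyst enantiomer that consumes the 2R ketone, should convert that enantiomer into (2R,4R)-cis-8-geranyl-5,7-dimethoxyflavan-4-ol F7.
- The unreacted (2S)-flavanone 18 is separated from F7 by chromatography; at most half of the material is carried on.

Step 8. The C2 configuration may erode through Lewis-acid-promoted opening and reclosure of ring C at 50 °C, or the geranyl double bonds may be attacked by the Lewis acid or by HI formed at the quench. The fallback sets out from 16 and returns at 19, and moves the demethylation in front of the stereocentre-forming step: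
- MgI2·OEt2 on the flavone 16 should give 8-geranyl-5-hydroxy-7-methoxyflavone F8.
- NaH and MOMCl in DMF convert the chelated phenol into 8-geranyl-7-methoxy-5-(methoxymethoxy)flavone F9.
- The CuH reduction of step 7 applied to F9 should give (2S)-8-geranyl-7-methoxy-5-(methoxymethoxy)flavanone F10.
- The chelation-activated peri acetal is cleaved with dilute HCl in MeOH at rt, conditions under which a 2-phenylflavanone should not racemise, to give 19.

Further compounds
F1 | step 6 | 2-geranyl-3,5-dimethoxyphenyl N,N-diethylcarbamate | CCN(CC)C(=O)Oc1cc(OC)cc(OC)c1C/C=C(\C)CCC=C(C)C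
F2 | step 6 | 2-geranyl-3,5-dimethoxyphenol | Oc1cc(OC)cc(OC)c1C/C=C(\C)CCC=C(C)C
F3 | step 6 | 3-geranyl-2-hydroxy-4,6-dimethoxybenzaldehyde | COc1cc(OC)c(C=O)c(O)c1C/C=C(\C)CCC=C(C)C
F4 | step 6 | racemic 2-geranyl-6-(1-hydroxy-3-phenylprop-2-yn-1-yl)-3,5-dimethoxyphenol | COc1cc(OC)c(C(O)C#Cc2ccccc2)c(O)c1C/C=C(\C)CCC=C(C)C
F5 | step 6 | 1-(3-geranyl-2-hydroxy-4,6-dimethoxyphenyl)-3-phenylprop-2-yn-1-one | COc1cc(OC)c(C(=O)C#Cc2ccccc2)c(O)c1C/C=C(\C)CCC=C(C)C
F6 | step 7 | racemic 8-geranyl-5,7-dimethoxyflavanone | COc1cc(OC)c2c(c1C/C=C(\C)CCC=C(C)C)OC(c1ccccc1)CC2=O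
F7 | step 7 | (2R,4R)-cis-8-geranyl-5,7-dimethoxyflavan-4-ol | COc1cc(OC)c2c(c1C/C=C(\C)CCC=C(C)C)O[C@@H](c1ccccc1)C[C@H]2O
F8 | step 8 | 8-geranyl-5-hydroxy-7-methoxyflavone | COc1cc(O)c2c(c1C/C=C(\C)CCC=C(C)C)oc(-c1ccccc1)cc2=O
F9 | step 8 | 8-geranyl-7-methoxy-5-(methoxymethoxy)flavone | COc1cc(OCOC)c2c(c1C/C=C(\C)CCC=C(C)C)oc(-c1ccccc1)cc2=O
F10 | step 8 | (2S)-8-geranyl-7-methoxy-5-(methoxymethoxy)flavanone | COc1cc(OCOC)c2c(c1C/C=C(\C)CCC=C(C)C)O[C@H](c1ccccc1)CC2=O
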